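Locants used throughout: C1 = carbinol carbon carrying the anisoate, C2=C3(CH3), C4, C5, C6–C7(CH3) = oxirane, C8, C9, C10, C11 = C(CH3)2 bonded back to C1.
Cuts, in retrosynthetic order: the oxirane oxygen (leaving an E-C6=C7 alkene), the ester C–O bond, the C7–CH3 bond (leaving a C7 enol triflate), and last C4–C5.
Enabling feature: in the deoxygenated eleven-membered ring, C2=C3–C4–C5–C6=C7 is an (E,E)-1,5-diene. Opening C4–C5 while closing C2–C7 (a Cope shift read backwards) contracts it to the cycloheptane C7–C8–C9–C10–C11–C1–C2, with isopropenyl (C3, C4) on C2 and vinyl (C6, C5) plus hydroxyl on C7.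
Rings in the forward sense: six-membered (3-methylcyclohexenone) → seven-membered (one-carbon siloxycyclopropane expansion) → eleven-membered (four-carbon anionic oxy-Cope expansion) → oxirane last, so no macrocyclisation is needed.
Stereochemistry: a CBS reduction sets a sacrificial C7 carbinol, a hydroxyl-directed epoxidation relays it to C1 (S), the chair Cope array of the trans-dialkenyl carbinol fixes both ring-E alkenes, and the D-fructose-derived Shi ketone sets 6R,7R.

Key step: step 12

Remark on the chemistry: C2 and C7 of the Cope precursor are erased in the rearrangement, so only their mutual trans relation matters. The enolate and the enol triflate are 6Z by the CIP rules because oxygen outranks C8, although the ring carbons C5 and C8 are trans; the same geometry is called 6E once methyl has replaced OTf.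

Step 1
Reactants: 1 3-methylcyclohex-2-en-1-one
Product: 2 [(3,3-dimethylcyclohex-1-en-1-yl)oxy]trimethylsilane
Conditions: MeMgBr, CuI·2LiCl (10 mol %), TMSCl, THF, −40 → 0 °C; Et3N, cold aq. NaHCO3
Reagents that add atoms: methylmagnesium bromide, C[Mg]Br; chlorotrimethylsilane, C[Si](C)(C)Cl
Why: Copper-catalysed conjugate addition of a Grignard reagent with in situ silylation, in which methyl transfer to the β-carbon builds the gem-dimethyl carbon C11 and TMSCl captures the enolate as the silyl enol ether on the hindered side, a regioisomer that deprotonation of 3,3-dimethylcyclohexanone would not give.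

Step 2
Reactants: 2 [(3,3-dimethylcyclohex-1-en-1-yl)oxy]trimethylsilane
Product: 3 rac-[(5,5-dimethylbicyclo[4.1.0]heptan-1-yl)oxy]trimethylsilane
Conditions: Et2Zn, CH2I2, Et2O, 0 °C → rt; pyridine quench
Reagents that add atoms: diiodomethane, ICI
Why: Simmons–Smith cyclopropanation (Furukawa variant), in which the electrophilic zinc carbenoid adds to the electron-rich enol ether bond and brings in the carbon that becomes C2, the two stereocentres of the racemic product being erased in the next step.

Step 3
Reactants: 3 rac-[(5,5-dimethylbicyclo[4.1.0]heptan-1-yl)oxy]trimethylsilane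
Product: 5 4,4-dimethylcyclohept-2-en-1-one, via 3-chloro-4,4-dimethylcycloheptan-1-one 4 (not isolated)
Conditions: FeCl3, DMF, 0 → 60 °C; crude product, NaOAc, MeOH, reflux
Reagents that add atoms: iron(III) chloride, Cl[Fe](Cl)Cl (chlorine only in 4)
Why: Saegusa-type oxidative ring expansion of a siloxycyclopropane, in which Fe(III) cleaves the internal cyclopropane bond to the ring-enlarged β-keto radical, chlorine transfer gives 4, and acetate-induced E1cB loss of HCl gives the cycloheptenone with C11 at the γ-position.

Step 4
Reactants: 5 4,4-dimethylcyclohept-2-en-1-one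
Product: 6 2-iodo-4,4-dimethylcyclohept-2-en-1-one
Conditions: I2, pyridine/CH2Cl2, 0 °C → rt
Reagents that add atoms: iodine, II
Why: α-Iodination of an enone by a Baylis–Hillman-type addition–iodination–elimination sequence with pyridine as the nucleophilic carrier, a reaction well established for 4,4-dialkylcycloalkenones.

Step 5
Reactants: 6 2-iodo-4,4-dimethylcyclohept-2-en-1-one
Product: 7 (1S)-2-iodo-4,4-dimethylcyclohept-2-en-1-ol
Conditions: (R)-Me-CBS (15 mol %), BH3·SMe2, THF, −20 °C; MeOH
Reagents that add atoms: none
Why: Corey–Bakshi–Shibata reduction, in which the iodoalkene arm is clearly the large and the C8 methylene the small substituent, so the (R)-oxazaborolidine should deliver hydride to give the (S)-carbinol at C7, the centre from which all absolute configuration is relayed.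

Step 6
Reactants: 7 (1S)-2-iodo-4,4-dimethylcyclohept-2-en-1-ol; 8 isopropenylboronic acid pinacol ester
Product: 9 (1S)-4,4-dimethyl-2-(prop-1-en-2-yl)cyclohept-2-en-1-ol
Conditions: Pd(dppf)Cl2·CH2Cl2 (5 mol %), K2CO3, THF/H2O, 55 °C
Reagents that add atoms: isopropenylboronic acid pinacol ester 8, CC(=C)B1OC(C)(C)C(C)(C)O1
Why: Suzuki–Miyaura coupling of an alkenyl iodide with an alkenylboronate, which tolerates the free allylic alcohol and, run after the reduction, avoids a cross-conjugated 2-alkenyl enone that could dimerise by Diels–Alder reaction.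

Step 7
Reactants: 9 (1S)-4,4-dimethyl-2-(prop-1-en-2-yl)cyclohept-2-en-1-ol
Product: 10 (1S,2S,7R)-6,6-dimethyl-1-(prop-1-en-2-yl)-8-oxabicyclo[5.1.0]octan-2-ol
Conditions: VO(acac)2 (3 mol %), t-BuOOH (decane), CH2Cl2, 0 °C
Reagents that add atoms: tert-butyl hydroperoxide, CC(C)(C)OO
Why: Vanadium-catalysed hydroxyl-directed epoxidation, in which the C7 vanadate delivers oxygen to the allylic C1=C2 bond rather than to the homoallylic isopropenyl group and on the hydroxyl-bearing face (the cis mode known for cycloheptenols), which sets C1 with the oxygen configuration of the target and C2 temporarily.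

Step 8
Reactants: 10 (1S,2S,7R)-6,6-dimethyl-1-(prop-1-en-2-yl)-8-oxabicyclo[5.1.0]octan-2-ol
Product: 11 (1R,7R)-6,6-dimethyl-1-(prop-1-en-2-yl)-8-oxabicyclo[5.1.0]octan-2-one
Conditions: Dess–Martin periodinane, NaHCO3, CH2Cl2, 0 °C → rt
Reagents that add atoms: none
Why: Dess–Martin oxidation under buffered conditions turns the relay carbinol into the ketone without opening the alkenyl oxirane, and C2 carries no hydrogen, so nothing can epimerise.

Step 9
Reactants: 11 (1R,7R)-6,6-dimethyl-1-(prop-1-en-2-yl)-8-oxabicyclo[5.1.0]octan-2-one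
Product: 13 (2S,3S)-3-hydroxy-4,4-dimethyl-2-(prop-1-en-2-yl)cycloheptan-1-one, via samarium(III) dienolate 12 (not isolated)
Conditions: SmI2 (2.2 equiv), THF/MeOH, −90 °C; pH 7 buffer
Reagents that add atoms: samarium diiodide, I[Sm]I (samarium and iodine only in 12)
Why: Samarium diiodide reduction of an α,β-epoxy ketone to the aldol, in which only the Cα–O bond (C2–O) breaks so that the C1–O centre is untouched, and 12 is protonated kinetically at the α-carbon by methanol, which keeps the isopropenyl group out of conjugation and should place it trans to the C1 oxygen (proton delivery on the alkoxide-bearing face, also the more stable arrangement).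

Step 10
Reactants: 13 (2S,3S)-3-hydroxy-4,4-dimethyl-2-(prop-1-en-2-yl)cycloheptan-1-one
Product: 14 (2S,3S)-3-[(tert-butyldimethylsilyl)oxy]-4,4-dimethyl-2-(prop-1-en-2-yl)cycloheptan-1-one
Conditions: TBSOTf, 2,6-lutidine, CH2Cl2, −78 → 0 °C
Reagents that add atoms: tert-butyldimethylsilyl triflate, CC(C)(C)[Si](C)(C)OS(=O)(=O)C(F)(F)F
Why: Silylation of a hindered secondary alcohol with the silyl triflate and a non-nucleophilic pyridine base, mild enough to avoid retro-aldol cleavage, dehydration or migration of the β,γ-double bond.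

Step 11
Reactants: 14 (2S,3S)-3-[(tert-butyldimethylsilyl)oxy]-4,4-dimethyl-2-(prop-1-en-2-yl)cycloheptan-1-one; 15 vinylmagnesium bromide
Product: 16 (1S,2S,3S)-3-[(tert-butyldimethylsilyl)oxy]-1-ethenyl-4,4-dimethyl-2-(prop-1-en-2-yl)cycloheptan-1-ol
Conditions: CeCl3 (anhydrous), THF, −78 °C; aq. work-up
Reagents that add atoms: vinylmagnesium bromide 15, C=C[Mg]Br
Why: Organocerium 1,2-addition, in which the weakly basic vinylcerium reagent should add to the carbonyl faster than it enolises the doubly activated C2–H or expels silanolate, and should approach C7 from the face opposite the neighbouring isopropenyl group, which sets C7 (S) with vinyl trans and hydroxyl cis to isopropenyl.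

Step 12
Reactants: 16 (1S,2S,3S)-3-[(tert-butyldimethylsilyl)oxy]-1-ethenyl-4,4-dimethyl-2-(prop-1-en-2-yl)cycloheptan-1-ol
Product: 19 (1Z,5E,7S)-7-[(tert-butyldimethylsilyl)oxy]-5,8,8-trimethylcycloundeca-1,5-dien-1-yl trifluoromethanesulfonate, via potassium alkoxide 17 (not isolated), via potassium enolate 18 (not isolated)
Conditions: KH, 18-crown-6, THF, 0 °C → rt; then Comins' reagent, −78 °C
Reagents that add atoms: Comins' reagent, N-(5-chloropyridin-2-yl)bis(trifluoromethanesulfonimide), O=S(=O)(N(c1ccc(Cl)cn1)S(=O)(=O)C(F)(F)F)C(F)(F)F; potassium hydride, [K+].[H-] (potassium only in 17 and 18)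
Why: KH/18-crown-6 converts 16 into the naked alkoxide 17, whose charge-accelerated [3,3]-sigmatropic shift (anionic oxy-Cope rearrangement, the established four-carbon ring expansion of 1,2-dialkenylcycloalkanols) forms C4–C5 and breaks C2–C7. The eleven-membered ring thus arises by expansion of the cycloheptane and not by end-to-end cyclisation, and formation of enolate 18 makes the shift irreversible against the usual Cope bias for the smaller ring. No stereocentre is created, since C2 and C7 are erased and C1 (S) lies outside the six-atom array and is carried through unchanged. The step needs alkene geometry: with vinyl and isopropenyl trans only the chair array is within reach, the ring bonds C2–C1 and C7–C8 are pseudo-equatorial and O– is pseudo-axial, so C1/C4 end up trans across C2=C3 and C5/C8 trans across C6=C7 with oxygen cis to C5. It also needs enolate regiochemistry, which is secured because the C6=C7 enolate is born in the pericyclic event and is O-sulfonylated at −78 °C before proton transfer to the C7=C8 isomer can set in. Silyl transfer from the secondary C1 oxygen to the tertiary alkoxide is uphill and hampered by the 1,3-trans relation of the two oxygens, and any such equilibrium would be drained by the rearrangement.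

Step 13
Reactants: 19 (1Z,5E,7S)-7-[(tert-butyldimethylsilyl)oxy]-5,8,8-trimethylcycloundeca-1,5-dien-1-yl trifluoromethanesulfonate
Product: 20 tert-butyldimethyl{[(1S,2E,6E)-3,7,11,11-tetramethylcycloundeca-2,6-dien-1-yl]oxy}silane
Conditions: MeMgBr, Fe(acac)3 (10 mol %), THF/NMP, −30 → 0 °C
Reagents that add atoms: methylmagnesium bromide, C[Mg]Br
Why: Iron-catalysed Kumada-type cross-coupling of an alkenyl triflate with a methyl Grignard reagent, fast at low temperature and stereoretentive, so that methyl takes the place of OTf and the ring-trans C6=C7 bond becomes the (6E)-trisubstituted alkene while the silyl ether is inert.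

Step 14
Reactants: 20 tert-butyldimethyl{[(1S,2E,6E)-3,7,11,11-tetramethylcycloundeca-2,6-dien-1-yl]oxy}silane
Product: 21 (1S,2E,6E)-3,7,11,11-tetramethylcycloundeca-2,6-dien-1-ol
Conditions: TBAF, THF, rt → 50 °C
Reagents that add atoms: none
Why: Fluoride-induced desilylation driven by Si–F bond formation, run without acid so that the 1,5-diene is not exposed to transannular cationic cyclisation.

Step 15
Reactants: 21 (1S,2E,6E)-3,7,11,11-tetramethylcycloundeca-2,6-dien-1-ol; 22 4-methoxybenzoyl chloride
Product: 23 (1S,2E,6E)-3,7,11,11-tetramethylcycloundeca-2,6-dien-1-yl 4-methoxybenzoate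
Conditions: Et3N, DMAP (cat.), CH2Cl2, rt → reflux
Reagents that add atoms: 4-methoxybenzoyl chloride 22, COc1ccc(cc1)C(Cl)=O
Why: DMAP-catalysed acylation through the acylpyridinium ion takes place at oxygen of the neopentylic allylic alcohol, so C1 keeps its configuration.

Step 16
Reactants: 23 (1S,2E,6E)-3,7,11,11-tetramethylcycloundeca-2,6-dien-1-yl 4-methoxybenzoate
Product: 24 (1S,2E,6R,7R)-6,7-epoxy-3,7,11,11-tetramethylcycloundec-2-en-1-yl 4-methoxybenzoate (target)
Conditions: D-fructose-derived Shi ketone (30 mol %), Oxone, K2CO3, Bu4NHSO4 (cat.), MeCN–DMM/aq. Na2B4O7–Na2EDTA, 0 °C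
Reagents that add atoms: potassium peroxymonosulfate (active component of Oxone), [K+].[O-]S(=O)(=O)OO
Why: Shi asymmetric epoxidation, in which the chiral dioxirane should attack the more nucleophilic C6=C7 bond because C2=C3 is deactivated by the allylic aroyloxy group and screened by C11, and the spiro transition state of the D-fructose-derived ketone gives the (R,R)-epoxide of an E-trisubstituted alkene, the ring conformers that expose either alkene face interconverting fast enough for the catalyst to choose.

Compound list
1 | 3-methylcyclohex-2-en-1-one | CC1=CC(=O)CCC1 | starting material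
2 | [(3,3-dimethylcyclohex-1-en-1-yl)oxy]trimethylsilane | CC1(C)CCCC(O[Si](C)(C)C)=C1 | intermediate
3 | rac-[(5,5-dimethylbicyclo[4.1.0]heptan-1-yl)oxy]trimethylsilane (cis-fused, racemic) | CC1(C)CCCC2(O[Si](C)(C)C)CC12 | intermediate
4 | rac-3-chloro-4,4-dimethylcycloheptan-1-one | CC1(C)CCCC(=O)CC1Cl | intermediate (not isolated)
5 | 4,4-dimethylcyclohept-2-en-1-one | CC1(C)CCCC(=O)C=C1 | intermediate
6 | 2-iodo-4,4-dimethylcyclohept-2-en-1-one | CC1(C)CCCC(=O)C(I)=C1 | intermediate
7 | (1S)-2-iodo-4,4-dimethylcyclohept-2-en-1-ol | O[C@H]1CCCC(C)(C)C=C1I | intermediate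
8 | isopropenylboronic acid pinacol ester | CC(=C)B1OC(C)(C)C(C)(C)O1 | starting material
9 | (1S)-4,4-dimethyl-2-(prop-1-en-2-yl)cyclohept-2-en-1-ol | O[C@H]1CCCC(C)(C)C=C1C(C)=C | intermediate
10 | (1S,2S,7R)-6,6-dimethyl-1-(prop-1-en-2-yl)-8-oxabicyclo[5.1.0]octan-2-ol (hydroxyl cis to oxirane oxygen) | O[C@H]1CCCC(C)(C)[C@H]2O[C@@]12C(C)=C | intermediate
11 | (1R,7R)-6,6-dimethyl-1-(prop-1-en-2-yl)-8-oxabicyclo[5.1.0]octan-2-one | O=C1CCCC(C)(C)[C@H]2O[C@@]12C(C)=C | intermediate
12 | samarium(III) dienolate–alkoxide from C2–O cleavage of 11 | CC(=C)C1=C(O[Sm](I)I)CCCC(C)(C)[C@H]1O[Sm](I)I | intermediate (not isolated)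
13 | (2S,3S)-3-hydroxy-4,4-dimethyl-2-(prop-1-en-2-yl)cycloheptan-1-one (isopropenyl trans to hydroxyl) | O=C1CCCC(C)(C)[C@@H](O)[C@@H]1C(C)=C | intermediate
14 | (2S,3S)-3-[(tert-butyldimethylsilyl)oxy]-4,4-dimethyl-2-(prop-1-en-2-yl)cycloheptan-1-one | O=C1CCCC(C)(C)[C@@H](O[Si](C)(C)C(C)(C)C)[C@@H]1C(C)=C | intermediate
15 | vinylmagnesium bromide | C=C[Mg]Br | starting material
16 | (1S,2S,3S)-3-[(tert-butyldimethylsilyl)oxy]-1-ethenyl-4,4-dimethyl-2-(prop-1-en-2-yl)cycloheptan-1-ol (vinyl trans to isopropenyl) | C=C[C@@]1(O)CCCC(C)(C)[C@@H](O[Si](C)(C)C(C)(C)C)[C@@H]1C(C)=C | intermediate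
17 | potassium alkoxide of 16 | C=C[C@@]1([O-])CCCC(C)(C)[C@@H](O[Si](C)(C)C(C)(C)C)[C@@H]1C(C)=C.[K+] | intermediate (not isolated)
18 | potassium (1Z,5E,7S)-7-[(tert-butyldimethylsilyl)oxy]-5,8,8-trimethylcycloundeca-1,5-dien-1-olate (O cis to C5) | CC(C)(C)[Si](C)(C)O[C@H]1/C=C(\C)CC/C=C(\[O-])CCCC1(C)C.[K+] | intermediate (not isolated)
19 | (1Z,5E,7S)-7-[(tert-butyldimethylsilyl)oxy]-5,8,8-trimethylcycloundeca-1,5-dien-1-yl trifluoromethanesulfonate (target locants: 2E,6Z; C5/C8 trans) | CC(C)(C)[Si](C)(C)O[C@H]1/C=C(\C)CC/C=C(\OS(=O)(=O)C(F)(F)F)CCCC1(C)C | intermediate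
20 | tert-butyldimethyl{[(1S,2E,6E)-3,7,11,11-tetramethylcycloundeca-2,6-dien-1-yl]oxy}silane | CC(C)(C)[Si](C)(C)O[C@H]1/C=C(\C)CC/C=C(\C)CCCC1(C)C | intermediate
21 | (1S,2E,6E)-3,7,11,11-tetramethylcycloundeca-2,6-dien-1-ol | O[C@H]1/C=C(\C)CC/C=C(\C)CCCC1(C)C | intermediate
22 | 4-methoxybenzoyl chloride | COc1ccc(cc1)C(Cl)=O | starting material
23 | (1S,2E,6E)-3,7,11,11-tetramethylcycloundeca-2,6-dien-1-yl 4-methoxybenzoate | COc1ccc(C(=O)O[C@H]2/C=C(\C)CC/C=C(\C)CCCC2(C)C)cc1 | intermediate
24 | (1S,2E,6R,7R)-6,7-epoxy-3,7,11,11-tetramethylcycloundec-2-en-1-yl 4-methoxybenzoate | COc1ccc(C(=O)O[C@H]2/C=C(\C)CC[C@H]3O[C@]3(C)CCCC2(C)C)cc1 | target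

Total step count: 16. Longest linear sequence: 16 steps, from 1 to 24; compounds 8, 15 and 22 are bought.

Steps most likely to fail

Step 12. The rearrangement may stall or leak through a boat array. The naked enolate may equilibrate by proton transfer before it is sulfonylated, or left-over hydride may consume the triflating agent. The fallback sets out from 16 and returns at 19, and it separates the pericyclic event from the sulfonylation. Carbinol 16 is rearranged with KH/18-crown-6 as before (17, then 18). The enolate is then captured at −78 °C with TMSCl/Et3N, a faster O-trapping, to give the isolable trimethylsilyl enol ether F1. This compound can be freed from crown ether and base, and its geometry can be checked. Methyllithium in THF at 0 °C then cleaves the O–SiMe3 bond and regenerates the crown-free lithium enolate F2 with position and geometry retained. Comins' reagent at −78 °C converts it into 19.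

Step 11. The organometal may enolise the doubly activated C2–H, with ensuing loss of silanolate, or may attack the wrong carbonyl face, which would put the two alkenyl groups cis. The fallback sets out from 11 and returns at 19, and it adds the vinyl group while C2 is still quaternary. Epoxy ketone 11 has no C2–H and no β-leaving group that an enolate could expel. Reagent 15 (THF, −78 °C) should add anti to the pseudo-axial C2–O bond (polar Felkin–Anh control) to give the epoxy carbinol F3. Palladium-catalysed formate hydrogenolysis of the alkenyl oxirane follows (Pd2(dba)3·CHCl3, n-Bu3P, HCO2H, Et3N, THF, rt). It delivers hydride to the more substituted allyl terminus C2 with inversion. This leaves the isopropenyl group terminal and places it trans to the vinyl group in the diol F4. The secondary hydroxyl is silylated selectively (TBSOTf, 1 equiv, 2,6-lutidine, −78 °C) to give the carbinol F5, which differs from 16 only at the two centres that the Cope shift erases. Under the conditions of step 12 its potassium alkoxide F6 should rearrange through the same chair array to enolate 18, which is trapped as 19.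

Step 16. The facial preference of the catalyst may be opposed by the conformational bias that the C1 substituent imposes on the ring, which would lead to poor facial selectivity, and oxidation may spread to C2=C3. The fallback sets out from 20 and returns at 24, and it changes the order of events so that a different C1 substituent steers the ring. Silyl ether 20 is epoxidised under the same Shi conditions. Its bulky silyloxy group screens C2=C3 and populates other ring conformers than the planar ester does, and the product is the epoxy silyl ether F7. TBAF in THF frees the epoxy alcohol F8. Acylation with 22 (Et3N, DMAP, CH2Cl2), which the oxirane tolerates because no acid is present, gives 24.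

Further compounds
F1 | step 12 | (1Z,5E,7S)-7-[(tert-butyldimethylsilyl)oxy]-5,8,8-trimethyl-1-[(trimethylsilyl)oxy]cycloundeca-1,5-diene | CC(C)(C)[Si](C)(C)O[C@H]1/C=C(\C)CC/C=C(\O[Si](C)(C)C)CCCC1(C)C
F2 | step 12 | lithium (1Z,5E,7S)-7-[(tert-butyldimethylsilyl)oxy]-5,8,8-trimethylcycloundeca-1,5-dien-1-olate | CC(C)(C)[Si](C)(C)O[C@H]1/C=C(\C)CC/C=C(\[O-])CCCC1(C)C.[Li+]
F3 | step 11 | (1R,2R,7R)-2-ethenyl-6,6-dimethyl-1-(prop-1-en-2-yl)-8-oxabicyclo[5.1.0]octan-2-ol | C=C[C@]1(O)CCCC(C)(C)[C@H]2O[C@@]12C(C)=C
F4 | step 11 | (1R,2R,3S)-1-ethenyl-4,4-dimethyl-2-(prop-1-en-2-yl)cycloheptane-1,3-diol | C=C[C@]1(O)CCCC(C)(C)[C@@H](O)[C@H]1C(C)=C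
F5 | step 11 | (1R,2R,3S)-3-[(tert-butyldimethylsilyl)oxy]-1-ethenyl-4,4-dimethyl-2-(prop-1-en-2-yl)cycloheptan-1-ol | C=C[C@]1(O)CCCC(C)(C)[C@@H](O[Si](C)(C)C(C)(C)C)[C@H]1C(C)=C
F6 | step 11 | potassium alkoxide of F5 | C=C[C@]1([O-])CCCC(C)(C)[C@@H](O[Si](C)(C)C(C)(C)C)[C@H]1C(C)=C.[K+]
F7 | step 16 | tert-butyl{[(1S,2E,6R,7R)-6,7-epoxy-3,7,11,11-tetramethylcycloundec-2-en-1-yl]oxy}dimethylsilane | CC(C)(C)[Si](C)(C)O[C@H]1/C=C(\C)CC[C@H]2O[C@]2(C)CCCC1(C)C
F8 | step 16 | (1S,2E,6R,7R)-6,7-epoxy-3,7,11,11-tetramethylcycloundec-2-en-1-ol | O[C@H]1/C=C(\C)CC[C@H]2O[C@]2(C)CCCC1(C)C
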